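Minutes, not percentage points per second, are the unit in which the violet run's left-handed loss is best counted.

all flasks: left-handed substrate 0.090 M; right-handed substrate 0.090 M; added ligand 0.79 mM
- violet: partner 2 equiv; precatalyst 2.1 mol%; run made earlier
- Saturday's: partner 2.00 equiv; precatalyst 1.4 mol%; time 5.0 min
- Friday's: partner 4.00 equiv; precatalyst 1.4 mol%; time 5.0 min

- violet (time / s: right-handed substrate / %, left-handed substrate / %): 20.0: 50.2, 49.7; 40.0: 49.5, 49.2; 50.0: 50.7, 49.9; 80.0: 50.0, 47.1; 120: 50.4, 44.4

(standard deviation of a reading: 0.5 percentage points)

- free catalyst is single-handed; left-handed substrate and right-handed substrate are mirror images of each other, charged as a racemate, each of them at the stated concentration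
- an excess is below zero if the other one leads
- no earlier run changes the charge of precatalyst; that part of a forecast is a guess

- which of the two ends with the higher excess of right-handed substrate over left-handed substrate among what is left of the two ("neither" if they lie within 2 percentage points) (Saturday's / Friday's / neither)
- excess of right-handed substrate over left-handed substrate among what is left of the two at the end, Saturday's
- excess of right-handed substrate over left-handed substrate among what is left of the two at the end, Friday's

Call the dose the natural logarithm of the ratio of right-handed to left-handed substrate left. The excess follows from it exactly: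

excess = (ratio − 1) / (ratio + 1)

The violet readings, each good to 0.5 percentage points, give a dose of 0.0159 at 50.0 s and 0.127 at 120 s. After this lag (induction period) the dose climbs at 0.0950 min⁻¹, as read, faster than the 0.0191 min⁻¹ read before it.

Two limits follow. If the rate grows in step with time throughout, the dose is the square of time over a dose time, and this dose time, the time in which the violet run's dose reaches 1 on such growth, reads 5.62 min. That gives the ceiling. If the rate stops growing at the late violet slope, the dose is that slope times the time after the lag, and that gives the floor. Both scale with precatalyst, which is a guess. No run changes the partner, so one power of it for the floor and two for the ceiling are guesses too.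

Saturday's ceiling: (1.4 mol%/2.1 mol%) × (time / dose time)² = 0.528, excess 25.8%

Saturday's floor: slope × (1.4 mol%/2.1 mol%) × (time − lag) = 0.264, excess 13.1%

Friday's ceiling: 2.11, excess 78.4%

Friday's floor: 0.528, excess 25.8%

The forecast, “Assuming roughly first order” in partner, gives 12% and 20% and names Friday's, with both values below these floors.

The flask gives 19.0% for Saturday's and 70.8% for Friday's, so Friday's leads, and both lie inside their brackets.

    left-handed product ⇌ right-handed product (k = 0.0200 s⁻¹)
    partner + catalyst intermediate B → free catalyst + right-handed product (k = 0.670 M⁻¹ s⁻¹)
    partner + precatalyst → free catalyst + spent reagent (k = 0.0170 M⁻¹ s⁻¹)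
    free catalyst + left-handed substrate ⇌ catalyst intermediate A (K = 120 M⁻¹, k = 650 M⁻¹ s⁻¹)
    free catalyst + right-handed substrate ⇌ catalyst intermediate B (K = 6.90 M⁻¹, k = 76.0 M⁻¹ s⁻¹)
    partner + catalyst intermediate A → free catalyst + left-handed product (k = 1.70 M⁻¹ s⁻¹)
    free catalyst + added ligand ⇌ idle complex, settled at all times (K = 490 M⁻¹)

At 5.00 min, 42.4% of the catalyst charged in Saturday's still stands as precatalyst. The dose time of 5.62 min, with the partner squared, serves once more on the neighbour of Saturday's charged with 1.20 equiv of partner: its ceiling dose reckons at 0.190, an excess of 9.47%, and that flask gives 7.38%.

The runs come from a simulation for an exercise; scatter was added.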